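**Retrosynthetic overview**
1. Target ⇒ (last step) reagent-controlled para-hydroxylative dearomatisation of the fully assembled, unprotected 2-acylamino-6-chloro-4-alkylphenol, the likely biosynthetic precursor. This step creates the quinol ring and its (R)-carbinol together.
2. Phenol ⇒ amide bond between 5-(3-amino-5-chloro-4-hydroxyphenyl)pentanoic acid and (2E,4S,6R)-4,6,8-trimethylnona-2,7-dienoic acid.
3. Aminophenol acid ⇒ C7 arene (3-chloro-4-hydroxybenzaldehyde, a 3,4-AHBA-type unit) plus a C4 Wittig salt, with a nitration before and one hydrogenation after.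
4. Dienoic acid ⇒ two olefinations (isopropylidene Wittig, then HWE) at the two ends of lipase-desymmetrised meso-2,4-dimethylpentane-1,5-diol. The syn-dimethyl array comes from the meso-anhydride.
5. Ring order: there is only one ring. It enters as the benzene ring of the aldehyde and becomes the cyclohexa-2,5-dienone in the final step.

Assumption: the facial sense of the chiral iodane on this substrate is not known in advance, so the (R,R)-reagent is written and its (S,S)-enantiomer is used instead if a pilot run shows the opposite sense; the minor carbinol epimer is a diastereomer and is removed by HPLC.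

**Step 1**
Reactants: 1 3-chloro-4-hydroxybenzaldehyde
Product: 2 3-chloro-4-hydroxy-5-nitrobenzaldehyde
Conditions: HNO3 (70%, 1.1 equiv), AcOH, 10 °C → rt
Reagents that add atoms: nitric acid, O[N+](=O)[O-]
Why: Electrophilic aromatic nitration, in which the hydroxyl group directs to its only free ortho position, which is also meta to the formyl group, so one regioisomer forms.

**Step 2**
Reactants: 2 3-chloro-4-hydroxy-5-nitrobenzaldehyde; 3 (3-carboxypropyl)triphenylphosphonium bromide
Product: 5 (E/Z)-5-(3-chloro-4-hydroxy-5-nitrophenyl)pent-4-enoic acid, via ylide carboxylate 4 (not isolated)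
Conditions: 3 (1.3 equiv), KOtBu (2.6 equiv), THF, 0 °C; add 2 + KOtBu (1.0 equiv) in THF, 0 °C → rt; then 1 M HCl
Reagents that add atoms: none
Why: Wittig olefination with the carboxylate-bearing non-stabilised ylide joins the C7 and C4 units without protecting groups (extra base keeps phenol and acid as spectator anions), and the alkene geometry does not matter because the double bond is hydrogenated next.

**Step 3**
Reactants: 5 (E/Z)-5-(3-chloro-4-hydroxy-5-nitrophenyl)pent-4-enoic acid
Product: 6 5-(3-amino-5-chloro-4-hydroxyphenyl)pentanoic acid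
Conditions: H2 (3 bar), Pt/C (5 wt% Pt), MeOH, rt; filtered under N2 and used at once
Reagents that add atoms: none
Why: Heterogeneous catalytic hydrogenation over platinum reduces the nitro group and the styrene double bond together and, unlike palladium, leaves the aryl chloride in place.

**Step 4**
Reactants: 7 meso-2,4-dimethylglutaric anhydride [(3R,5S)-3,5-dimethyloxane-2,6-dione, methyl groups cis]
Product: 8 meso-(2R,4S)-2,4-dimethylpentane-1,5-diol
Conditions: LiAlH4 (2 equiv), THF, 0 °C → reflux; H2O/NaOH work-up
Reagents that add atoms: none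
Why: Hydride reduction of the cyclic anhydride to the diol does not touch the two methyl-bearing carbons, so the cis (later syn-1,3-dimethyl) relationship is carried over.

**Step 5**
Reactants: 8 meso-(2R,4S)-2,4-dimethylpentane-1,5-diol
Product: 9 (2S,4R)-5-hydroxy-2,4-dimethylpentyl acetate
Conditions: Amano lipase AK (Pseudomonas fluorescens), vinyl acetate (4 equiv), THF, 0 °C → rt
Reagents that add atoms: vinyl acetate, C=COC(C)=O
Why: Enzymatic desymmetrisation by irreversible lipase transesterification acetylates only the hydroxymethyl group next to the (S)-carbon, which turns the meso-diol into one enantiomer (typically >98% ee) and fixes the absolute configuration of both methyl-bearing carbons (later C-4 S and C-6 R of the acyl chain).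

**Step 6**
Reactants: 9 (2S,4R)-5-hydroxy-2,4-dimethylpentyl acetate
Product: 10 (2S,4R)-2,4-dimethyl-5-oxopentyl acetate
Conditions: TEMPO (10 mol%), PhI(OAc)2 (1.1 equiv), CH2Cl2, rt
Reagents that add atoms: none
Why: Nitroxyl-catalysed alcohol oxidation (TEMPO/PhI(OAc)2) stops at the aldehyde under nearly neutral conditions, so the α-stereocentre is not epimerised and the acetate survives.

**Step 7**
Reactants: 10 (2S,4R)-2,4-dimethyl-5-oxopentyl acetate; 11 isopropyltriphenylphosphonium iodide
Product: 14 (2S,4R)-2,4,6-trimethylhept-5-en-1-ol, via isopropylidene ylide 12 (not isolated), via alkenyl acetate 13 (not isolated)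
Conditions: 11 (1.4 equiv), n-BuLi (1.35 equiv), THF, 0 °C; 10, −78 °C → 0 °C; then MeOH, K2CO3 (0.3 equiv), rt
Reagents that add atoms: none
Why: Wittig olefination with the non-stabilised ylide at low temperature is faster than enolisation of the α-methyl aldehyde or attack on the acetate, and base-catalysed transesterification with methanol in the same flask frees the primary alcohol.

**Step 8**
Reactants: 14 (2S,4R)-2,4,6-trimethylhept-5-en-1-ol
Product: 15 (2S,4R)-2,4,6-trimethylhept-5-enal
Conditions: TEMPO (10 mol%), PhI(OAc)2 (1.1 equiv), CH2Cl2, 0 °C → rt; used crude (volatile)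
Reagents that add atoms: none
Why: The same nitroxyl-catalysed oxidation leaves trisubstituted alkenes alone (as in the oxidation of nerol or citronellol) and does not epimerise the α-methyl aldehyde.

**Step 9**
Reactants: 15 (2S,4R)-2,4,6-trimethylhept-5-enal; 16 diethylphosphonoacetic acid
Product: 17 (2E,4S,6R)-4,6,8-trimethylnona-2,7-dienoic acid
Conditions: 16 (1.2 equiv), Zn(OTf)2 (2.2 equiv), TMEDA (1.3 equiv), DBU (4 equiv), THF, rt; then 1 M HCl
Reagents that add atoms: none
Why: Horner–Wadsworth–Emmons olefination of the zinc-chelated phosphonoacetate with amine bases gives the (E)-enoic acid directly from an α-branched aldehyde, is mild enough to keep the α-stereocentre, and saves an ester hydrolysis.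

**Step 10**
Reactants: 17 (2E,4S,6R)-4,6,8-trimethylnona-2,7-dienoic acid; 6 5-(3-amino-5-chloro-4-hydroxyphenyl)pentanoic acid
Product: 19 5-(3-chloro-4-hydroxy-5-{[(2E,4S,6R)-4,6,8-trimethylnona-2,7-dienoyl]amino}phenyl)pentanoic acid, via mixed carbonic anhydride 18 (not isolated)
Conditions: isobutyl chloroformate (1.0 equiv), N-methylmorpholine (1.05 equiv), THF, −20 °C, 20 min; then 6 (1.05 equiv) in DMF, −20 °C → rt
Reagents that add atoms: isobutyl chloroformate, CC(C)COC(=O)Cl (its atoms stay only in 18)
Why: Mixed-anhydride amide coupling activates only acid 17 before 6 is added, and the aniline nitrogen is by far the best nucleophile of 6 (any O-acyl product shifts to nitrogen), so neither the phenol nor the carboxylic acid of 6 needs protection.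

**Step 11**
Reactants: 19 5-(3-chloro-4-hydroxy-5-{[(2E,4S,6R)-4,6,8-trimethylnona-2,7-dienoyl]amino}phenyl)pentanoic acid
Product: 21 5-[(1R)-3-chloro-1-hydroxy-4-oxo-5-{[(2E,4S,6R)-4,6,8-trimethylnona-2,7-dienoyl]amino}cyclohexa-2,5-dien-1-yl]pentanoic acid (CNP0128873.1), via aryloxy-iodane 20 (not isolated)
Conditions: (R,R)-2-iodo-1,3-bis[1-(mesitylcarbamoyl)ethoxy]benzene (1.3 equiv), mCPBA (1.15 equiv), AcOH/CH2Cl2, rt, 12 h (peracid fully consumed, 1H NMR check), evaporate; then 19, MeCN/H2O 9:1, −20 °C → 0 °C; reversed-phase HPLC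
Reagents that add atoms: water, O; (R,R)-2-(diacetoxyiodo)-1,3-bis[1-(mesitylcarbamoyl)ethoxy]benzene made in the flask, CC(=O)OI(OC(C)=O)c1c(O[C@H](C)C(=O)Nc2c(C)cc(C)cc2C)cccc1O[C@H](C)C(=O)Nc1c(C)cc(C)cc1C (its atoms stay only in 20)
Why: Proposed new method: the phenol oxygen of 19 displaces one acetate of the trivalent-iodine reagent to give 20, in which the folded lactamide arms (N–H···O hydrogen bonds to the iodine ligands and to the substrate anilide, which is distinguished from the small chlorine on the other flank) cover one ring face, so water adds to the para carbon from the open face as the iodoarene leaves and sets the (R)-carbinol, the laboratory counterpart of the monooxygenase para-hydroxylation presumed for manumycin-type quinols; the closest known reaction types are the PhI(OAc)2/H2O oxidation of 4-alkylphenols to p-quinols and the chiral aryl-iodide-catalysed enantioselective hydrative para-dearomatisation of 2-substituted 4-alkylphenols, and the iodane is pre-formed and used stoichiometrically because a peracid co-oxidant would epoxidise the trisubstituted alkene.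

**Compound list**
1 | 3-chloro-4-hydroxybenzaldehyde | O=Cc1ccc(O)c(Cl)c1 | starting material
2 | 3-chloro-4-hydroxy-5-nitrobenzaldehyde | O=Cc1cc(Cl)c(O)c([N+](=O)[O-])c1 | intermediate
3 | (3-carboxypropyl)triphenylphosphonium bromide | OC(=O)CCC[P+](c1ccccc1)(c1ccccc1)c1ccccc1.[Br-] | starting material
4 | ylide carboxylate, potassium 4-(triphenyl-λ5-phosphanylidene)butanoate (not isolated) | [K+].[O-]C(=O)CCC=P(c1ccccc1)(c1ccccc1)c1ccccc1 | intermediate
5 | (E/Z)-5-(3-chloro-4-hydroxy-5-nitrophenyl)pent-4-enoic acid | OC(=O)CCC=Cc1cc(Cl)c(O)c([N+](=O)[O-])c1 | intermediate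
6 | 5-(3-amino-5-chloro-4-hydroxyphenyl)pentanoic acid | Nc1cc(CCCCC(=O)O)cc(Cl)c1O | intermediate
7 | meso-2,4-dimethylglutaric anhydride, (3R,5S)-3,5-dimethyloxane-2,6-dione | O=C1[C@H](C)C[C@H](C)C(=O)O1 | starting material
8 | meso-(2R,4S)-2,4-dimethylpentane-1,5-diol | OC[C@H](C)C[C@H](C)CO | intermediate
9 | (2S,4R)-5-hydroxy-2,4-dimethylpentyl acetate | OC[C@H](C)C[C@H](C)COC(C)=O | intermediate
10 | (2S,4R)-2,4-dimethyl-5-oxopentyl acetate | O=C[C@H](C)C[C@H](C)COC(C)=O | intermediate
11 | isopropyltriphenylphosphonium iodide | CC(C)[P+](c1ccccc1)(c1ccccc1)c1ccccc1.[I-] | starting material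
12 | isopropylidene ylide, (propan-2-ylidene)triphenyl-λ5-phosphane (not isolated) | CC(C)=P(c1ccccc1)(c1ccccc1)c1ccccc1 | intermediate
13 | alkenyl acetate, (2S,4R)-2,4,6-trimethylhept-5-en-1-yl acetate (not isolated) | CC(C)=C[C@H](C)C[C@H](C)COC(C)=O | intermediate
14 | (2S,4R)-2,4,6-trimethylhept-5-en-1-ol | CC(C)=C[C@H](C)C[C@H](C)CO | intermediate
15 | (2S,4R)-2,4,6-trimethylhept-5-enal | CC(C)=C[C@H](C)C[C@H](C)C=O | intermediate
16 | diethylphosphonoacetic acid | CCOP(=O)(CC(=O)O)OCC | starting material
17 | (2E,4S,6R)-4,6,8-trimethylnona-2,7-dienoic acid | CC(C)=C[C@H](C)C[C@H](C)/C=C/C(=O)O | intermediate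
18 | mixed carbonic anhydride of 17 with isobutyl hydrogen carbonate (not isolated) | CC(C)=C[C@H](C)C[C@H](C)/C=C/C(=O)OC(=O)OCC(C)C | intermediate
19 | 5-(3-chloro-4-hydroxy-5-{[(2E,4S,6R)-4,6,8-trimethylnona-2,7-dienoyl]amino}phenyl)pentanoic acid | CC(C)=C[C@H](C)C[C@H](C)/C=C/C(=O)Nc1cc(CCCCC(=O)O)cc(Cl)c1O | intermediate
20 | aryloxy-iodane, acetoxy(aryloxy)-λ3-iodane with the phenol oxygen of 19 bound to the iodine of the (R,R)-bis(lactamide) aryl group (not isolated) | CC(C)=C[C@H](C)C[C@H](C)/C=C/C(=O)Nc1cc(CCCCC(=O)O)cc(Cl)c1OI(OC(C)=O)c1c(O[C@H](C)C(=O)Nc2c(C)cc(C)cc2C)cccc1O[C@H](C)C(=O)Nc1c(C)cc(C)cc1C | intermediate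
21 | 5-[(1R)-3-chloro-1-hydroxy-4-oxo-5-{[(2E,4S,6R)-4,6,8-trimethylnona-2,7-dienoyl]amino}cyclohexa-2,5-dien-1-yl]pentanoic acid | CC(C)=C[C@H](C)C[C@H](C)/C=C/C(=O)NC1=C[C@](O)(CCCCC(=O)O)C=C(Cl)C1=O | target

**Total step count:** 11. **Longest linear sequence:** 8 (steps 4–11, from 7).

**Steps most likely to fail**

Step 11 may give too little facial selectivity, or the hindered iodane may react slowly with a 2,6-disubstituted phenol. The fallback gives up reagent control and relies on diastereomer separation with recycling. It sets out from 19, which is oxidised with plain PhI(OAc)2 in MeCN/H2O to a roughly 1:1 mixture of 21 and the (1S)-epimeric quinol F1. The two are diastereomers because the acyl chain is enantiopure, so they are separated by preparative HPLC and the route is rejoined at 21. F1 is returned to 19 by reductive aromatisation (Zn, AcOH, loss of water) and oxidised again.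

Step 7 may epimerise the α-methyl aldehyde under the strongly basic ylide, and the products are volatile. The fallback replaces the basic olefination by a neutral one followed by cross-coupling. It sets out from 10, which undergoes Ramirez olefination (CBr4, PPh3, CH2Cl2, 0 °C) to (2S,4R)-6,6-dibromo-2,4-dimethylhex-5-en-1-yl acetate F2. Double Negishi methylation (Me2Zn, Pd(PtBu3)2 catalyst, THF) then gives the isobutenyl group and rejoins the route at 13. Compound 13 is methanolysed to 14 as before.

Step 2 is a Wittig reaction between two anionic partners in the presence of a nitroarene. The fallback uses a stabilised, less basic vinylogous phosphonate. It sets out from 2, which reacts with triethyl 4-phosphonocrotonate and LiHMDS (2.2 equiv, THF) to give ethyl (2E,4E)-5-(3-chloro-4-hydroxy-5-nitrophenyl)penta-2,4-dienoate F3. Saponification with LiOH in THF/H2O gives (2E,4E)-5-(3-chloro-4-hydroxy-5-nitrophenyl)penta-2,4-dienoic acid F4. Hydrogenation over Pt/C reduces both double bonds and the nitro group and rejoins the route at 6.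

**Further compounds**
F1 | step 11 | 5-[(1S)-3-chloro-1-hydroxy-4-oxo-5-{[(2E,4S,6R)-4,6,8-trimethylnona-2,7-dienoyl]amino}cyclohexa-2,5-dien-1-yl]pentanoic acid | CC(C)=C[C@H](C)C[C@H](C)/C=C/C(=O)NC1=C[C@@](O)(CCCCC(=O)O)C=C(Cl)C1=O
F2 | step 7 | (2S,4R)-6,6-dibromo-2,4-dimethylhex-5-en-1-yl acetate | BrC(Br)=C[C@H](C)C[C@H](C)COC(C)=O
F3 | step 2 | ethyl (2E,4E)-5-(3-chloro-4-hydroxy-5-nitrophenyl)penta-2,4-dienoate | CCOC(=O)/C=C/C=C/c1cc(Cl)c(O)c([N+](=O)[O-])c1
F4 | step 2 | (2E,4E)-5-(3-chloro-4-hydroxy-5-nitrophenyl)penta-2,4-dienoic acid | OC(=O)/C=C/C=C/c1cc(Cl)c(O)c([N+](=O)[O-])c1
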